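The pyrrole ring is disconnected at C2–C3 and C4–C5. Because C3 and C4 carry only hydrogen, they can be delivered as a two-carbon acetylene surrogate. C2–N1–C5 comes from the glycine imine of icosanal, and the glycine ester carbon later becomes the formyl group. One AgOAc-catalysed azomethine ylide cycloaddition between methyl N-icosylideneglycinate and (E)-1,2-bis(phenylsulfonyl)ethene forms both ring C–C bonds and the five-membered ring. The two sulfonyl groups are then expelled as sulfinate, so aromatisation needs no oxidant. The precursor is simply the freshly made imino ester with its C19 chain already on the future C5.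

Key step: step 3

Assumption: cycloadduct 7 is drawn as one racemic diastereomer and intermediate 8 as one alkene isomer; other diastereomers or alkene isomers would converge on 9, because step 4 removes all four sp3 centres.

Step 1
Reactants: 1 icosan-1-ol
Product: 2 icosanal
Conditions: TEMPO (10 mol %), PhI(OAc)2 (1.1 equiv), CH2Cl2, rt
Reagents that add atoms: none
Why: Oxoammonium-mediated alcohol oxidation (TEMPO with (diacetoxyiodo)benzene) under anhydrous conditions should stop at the aldehyde, and the substrate carries no other reactive group.

Step 2
Reactants: 2 icosanal; 3 glycine methyl ester hydrochloride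
Product: 5 methyl 2-[(E)-icosylideneamino]acetate, via glycine methyl ester free base 4 (not isolated)
Conditions: Et3N (1.05 equiv), MgSO4, CH2Cl2, 0 °C to rt; quick cold water wash, Na2SO4, concentrate below 25 °C; crude used at once
Reagents that add atoms: none
Why: Imine (Schiff base) condensation in which Et3N frees the amine and MgSO4 removes the water; the E imine is the thermodynamic isomer, and the wash removes chloride that would otherwise precipitate the silver catalyst of step 3.

Step 3
Reactants: 5 methyl 2-[(E)-icosylideneamino]acetate (1.2 equiv); 6 (E)-1,2-bis(phenylsulfonyl)ethene (1.0 equiv)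
Product: 7 methyl (2S*,3S*,4S*,5R*)-5-nonadecyl-3,4-bis(phenylsulfonyl)pyrrolidine-2-carboxylate (racemic; ester and nonadecyl cis, the two sulfonyl groups trans, C3 sulfonyl trans to the ester)
Conditions: AgOAc (10 mol %), PPh3 (10 mol %), Et3N (20 mol %), CH2Cl2, 0 °C to rt, dark
Reagents that add atoms: none
Why: N,O-Chelation of imino ester 5 to monovalent silver (AgOAc) acidifies the glycine CH2, so Et3N or acetate removes a proton there and gives the W-shaped N-metalated azomethine ylide, which adds to the doubly activated alkene 6 and forms C2–C3 and C4–C5 in one operation. The closest known reaction type is the silver- or copper-catalysed 1,3-dipolar cycloaddition of α-imino ester ylides with vinyl sulfones and 1,2-bis(sulfonyl)ethenes. The pyrrolidine ring closes in the intermolecular [3+2] mode, either as a concerted suprafacial six-electron cycloaddition or, if stepwise, by Michael addition followed by a 5-endo-trig Mannich closure of the α-sulfonyl carbanion onto the silver-activated imine. C2 and C5 should come out cis because the chelated ylide holds the ester and the alkyl chain on the same side, C3 and C4 trans because the E geometry of 6 is transferred suprafacially, and the relation between these two pairs is decided by the endo or exo approach of 6 to the metal-bound dipole; the adduct is racemic since nothing chiral is present. None of this stereochemistry has to be controlled, because step 4 destroys all four centres, and regiochemistry cannot arise because 6 is symmetrical. The selectivity that the step does need is chemoselectivity, ylide formation and trapping before imine–enamine tautomerisation or self-condensation of the enolisable imine, and it is secured by the chelate-enhanced acidity of the glycine position of 5, the mild base and the high electrophilicity of 6.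

Step 4
Reactants: 7 methyl (2S*,3S*,4S*,5R*)-5-nonadecyl-3,4-bis(phenylsulfonyl)pyrrolidine-2-carboxylate
Product: 9 methyl 5-nonadecyl-1H-pyrrole-2-carboxylate, via monosulfonyl dihydropyrrole 8 (not isolated)
Conditions: DBU (3 equiv), THF, rt to 50 °C
Reagents that add atoms: none
Why: Two successive base-induced eliminations of benzenesulfinate (E1cB type: first across C2–C3 from the ester-acidified C2–H, then vinylogous expulsion of the C4 sulfinate from the enamine and tautomerisation) are driven by aromatisation and erase all four stereocentres.

Step 5
Reactants: 9 methyl 5-nonadecyl-1H-pyrrole-2-carboxylate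
Product: 10 N-methoxy-N-methyl-5-nonadecyl-1H-pyrrole-2-carboxamide
Conditions: MeNHOMe·HCl (3 equiv), i-PrMgCl (7 equiv), THF, −20 °C to rt; aq. NH4Cl
Reagents that add atoms: N,O-dimethylhydroxylamine hydrochloride, CNOC.Cl
Why: Weinreb amide formation by ester aminolysis with the chloromagnesium amide of N,O-dimethylhydroxylamine made in situ; one further equivalent of i-PrMgCl is consumed by the pyrrole N–H, and the amide once formed is protected from further addition by its magnesium chelate.

Step 6
Reactants: 10 N-methoxy-N-methyl-5-nonadecyl-1H-pyrrole-2-carboxamide
Product: 11 5-nonadecyl-1H-pyrrole-2-carbaldehyde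
Conditions: LiAlH4 (2 equiv), THF, −40 to 0 °C; aq. potassium sodium tartrate work-up
Reagents that add atoms: none
Why: Weinreb amide reduction: after deprotonation of the N–H, hydride addition should give a chelated tetrahedral aluminate that is stable at low temperature and releases the aldehyde only on aqueous work-up, which prevents over-reduction.

Compound list
1 | icosan-1-ol | CCCCCCCCCCCCCCCCCCCCO | starting material
2 | icosanal | CCCCCCCCCCCCCCCCCCCC=O | intermediate
3 | glycine methyl ester hydrochloride | COC(=O)CN.Cl | starting material
4 | glycine methyl ester (free base, not isolated) | COC(=O)CN | intermediate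
5 | methyl 2-[(E)-icosylideneamino]acetate | CCCCCCCCCCCCCCCCCCC/C=N/CC(=O)OC | intermediate
6 | (E)-1,2-bis(phenylsulfonyl)ethene | O=S(=O)(/C=C/S(=O)(=O)c1ccccc1)c1ccccc1 | starting material
7 | methyl (2S*,3S*,4S*,5R*)-5-nonadecyl-3,4-bis(phenylsulfonyl)pyrrolidine-2-carboxylate (racemic, one enantiomer drawn) | COC(=O)[C@@H]1N[C@H](CCCCCCCCCCCCCCCCCCC)[C@H](S(=O)(=O)c2ccccc2)[C@H]1S(=O)(=O)c2ccccc2 | intermediate
8 | methyl (4R*,5R*)-5-nonadecyl-4-(phenylsulfonyl)-4,5-dihydro-1H-pyrrole-2-carboxylate (racemic, sulfonyl and nonadecyl cis, not isolated) | COC(=O)C1=C[C@@H](S(=O)(=O)c2ccccc2)[C@@H](CCCCCCCCCCCCCCCCCCC)N1 | intermediate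
9 | methyl 5-nonadecyl-1H-pyrrole-2-carboxylate | CCCCCCCCCCCCCCCCCCCc1ccc(C(=O)OC)[nH]1 | intermediate
10 | N-methoxy-N-methyl-5-nonadecyl-1H-pyrrole-2-carboxamide | CCCCCCCCCCCCCCCCCCCc1ccc(C(=O)N(C)OC)[nH]1 | intermediate
11 | 5-nonadecyl-1H-pyrrole-2-carbaldehyde | CCCCCCCCCCCCCCCCCCCc1ccc(C=O)[nH]1 | target

Total step count: 6. Longest linear sequence: 6 steps (1 to 11).

Steps most likely to fail

Step 3. The enolisable imine may tautomerise to its enamine and self-condense faster than the silver-bound ylide is formed and trapped, so that little cycloadduct results. The fallback sets out from icosanal 2 and builds the ring by a Paal–Knorr condensation instead of a dipolar cycloaddition. Addition of commercial 2-(1,3-dioxan-2-yl)ethylmagnesium bromide to 2 (THF, 0 °C) should give racemic 1-(1,3-dioxan-2-yl)docosan-3-ol F1. Dess–Martin oxidation should give 1-(1,3-dioxan-2-yl)docosan-3-one F2. Heating F2 with NH4OAc in aqueous AcOH should unmask the acetal to 4-oxotricosanal F3 in the flask and condense it with ammonia to 2-nonadecyl-1H-pyrrole F4. Vilsmeier–Haack formylation of F4 (POCl3, DMF; aq. NaOAc) at the free α-position C5 comes back to the route at target 11.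

Step 2. During condensation and work-up, amine base and water may cause aldol-type self-condensation or hydrolysis of the imine, and chloride carried over would deactivate the silver catalyst. The fallback sets out from 2 and makes the imine by a Staudinger/aza-Wittig sequence under neutral, anhydrous, chloride-free conditions. Methyl azidoacetate and PPh3 (THF, rt, loss of N2) should give methyl 2-[(triphenyl-λ5-phosphanylidene)amino]acetate F5, which condenses with 2 to give imine 5. The route is rejoined at 5, whose solution goes directly into step 3.

Step 5. Aminolysis may stall because the N-magnesiated pyrrole ring donates into the ester carbonyl and lowers its electrophilicity, and slow addition of the Grignard reagent may compete on warming. The fallback sets out from 9 and activates the carboxyl group as the free acid instead. Saponification (NaOH, aq. MeOH/THF, 60 °C; acidification at 0 °C to avoid decarboxylation) should give 5-nonadecyl-1H-pyrrole-2-carboxylic acid F6. Coupling of F6 with N,O-dimethylhydroxylamine hydrochloride (EDC·HCl, HOBt, i-Pr2NEt, CH2Cl2/DMF) comes back to the route at Weinreb amide 10.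

Further compounds
F1 | step 3 | 1-(1,3-dioxan-2-yl)docosan-3-ol (racemic) | CCCCCCCCCCCCCCCCCCCC(O)CCC1OCCCO1
F2 | step 3 | 1-(1,3-dioxan-2-yl)docosan-3-one | CCCCCCCCCCCCCCCCCCCC(=O)CCC1OCCCO1
F3 | step 3 | 4-oxotricosanal | CCCCCCCCCCCCCCCCCCCC(=O)CCC=O
F4 | step 3 | 2-nonadecyl-1H-pyrrole | CCCCCCCCCCCCCCCCCCCc1ccc[nH]1
F5 | step 2 | methyl 2-[(triphenyl-λ5-phosphanylidene)amino]acetate | COC(=O)CN=P(c1ccccc1)(c1ccccc1)c1ccccc1
F6 | step 5 | 5-nonadecyl-1H-pyrrole-2-carboxylic acid | CCCCCCCCCCCCCCCCCCCc1ccc(C(=O)O)[nH]1
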